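The numbers come from no measurement, and the outcome is calculated.

I am handing you this flask; its neighbour with less solid substrate stands beside it and comes later.

solid substrate 0.050 M; protic impurity 5.00 mM; time 20 min

    starting material ⇌ target (K1 = 2.73, k1 = 1.01 s⁻¹)
    starting material + protic impurity → quenched substrate (k2 = 5.65 M⁻¹ s⁻¹)
    solid substrate ⇌ starting material, rate k3*(cs3 - [starting material]) while solid is left; crystals form when [starting material] > cs3 (cs3 = 2.1 mM, k3 = 0.0713 s⁻¹)
    isomer of the product ⇌ starting material (k4 = 0.0812 s⁻¹)
    target ⇌ isomer of the product (K5 = 0.68, k5 = 0.00967 s⁻¹)

- given per volume of solution although it is solid: solid substrate
- at the start none of the solid substrate is in solution
- what has only dissolved of solid substrate counts as not reacted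
- the reaction counts as stopped when no species that holds the solid substrate changes by six tenths of a point or more over the second half of the time
- run time (flask): 20 min

- which holds at 20 min: what has brought the reaction to rest, or that it has not come to rest (for what has run out or reacted, a solid counts together with what of it has only dissolved) (forward and back rates have come level / it is still moving / all of the solid substrate has reacted)
- part of the solid substrate that has turned into other species by 20 min (what has only dissolved does not count)
- amount of target at 20 min, in percent of the solid substrate charged

In the flask, solid substrate dissolves into starting material, which passes on to target and isomer of the product, while the protic impurity quenches some of it. I reckon in fractions of the charge. While solid stands, dissolved starting material tends to its saturation share, 4.20%. In powers of ten, target then lies 0.436 decades above that share and isomer of the product 0.269, which makes 11.5% and 7.80%. The protic impurity, the limiting reagent of the quench, adds its own 10.0% as quenched substrate.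

The sum of these three shares I call the saturation debt, what the solution must draw from the solid and turn into other species before it can rest: 29.3%. The debt plus the dissolved share is less than the charge, so solid should remain when you come. At saturation the protic impurity has a half-life of 0.974 min, far shorter than the 20 min of the run, so I expect rest by then. Add no protic impurity: while solid stands, each share of it enters the debt one for one.

The forecast says forward and back rates have come level, with 29.3% converted and 11.5% of target, on the ground that “all the relaxation times are a few minutes at most”. My reckoning gives the same figures.

The simulation gives forward and back rates have come level, with 29.3% converted and 11.5% of target, and the largest change of a substrate, an intermediate or a product in this flask over the second half of the time is 0.074 percentage points. Taking away half of the impurity's share leaves a debt of 24.3%; this flask run with that reduced charge converts 24.3%.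

In the neighbour flask, with 0.030 M of solid substrate, the same debt spread over the smaller charge comes to 48.8%, with target at 19.1%. The neighbour flask converts 48.8% and holds 19.1% of target.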